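## Structural features

The target is a flavonol: benzene ring A (C4a, C5, C6, C7, C8, C8a) is fused through the C4a–C8a bond to 4-pyranone ring C (O1, C2, C3, C4), and ring C carries the guaiacyl ring B through the C2–C1' bond. There is no stereocentre and no stereogenic axis, so every selectivity question is one of position. Five oxygens sit on the periphery: the enolic O3–H on ring C, the O5–H on ring A that is hydrogen-bonded to the C4 carbonyl, the hydrogen sulfate on O7, and the 3'-methoxy and 4'-hydroxy groups on ring B. The fragile group is the aryl sulfate monoester: it is cleaved by acid (autocatalytically in its own acid form) and makes every later intermediate ionic, so it must come late and meet only neutral or basic conditions afterwards. The 3-oxygenated 4-pyranone is also sensitive to strong nucleophiles. The carbon skeleton is easy; the real difficulty is to tell O7 from O5, O3 and O4', four acidic hydroxyl groups, of which O5 and O7 are equivalent in the phloroglucinol unit from which ring A is normally taken. The key step exploits the fact that ring A is a resorcinol unit: C5–O and C7–O are meta across C6–H, with C5 next to the fusion carbon C4a and C8–H next to C8a. That is exactly the pattern a vinylketene and an alkoxyacetylene deliver, with the ketene oxygen as free O5–H and the acetylene oxygen as an ether on O7. Ring C with its C3 oxygen is the 5-hydroxy-4-pyranone core of 1, so rings C and B can be in place before ring A exists.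

## Logic of the disconnections

**22 to 21.** The O3–CH2Ph and O4'–CH2Ph bonds are cut last, together with the exchange of the ammonium counter-ion for a proton. Hydrogenolysis is neutral and is the one deprotection mode that the O7–S bond tolerates. The gain is a fully differentiated, storable precursor. The demand is that hydrogen on palladium leaves C2=C3 and the sulfate alone.

**21 to 20.** The O7–S bond is cut. The sulfate is introduced when O7–H is the only free hydroxyl that is not chelated. The gain is a neutral, chromatographable precursor. The demand is that O5–H stays out, which its hydrogen bond to the C4 carbonyl should secure.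

**20 to 19.** The O7–C(CH3)3 bond is cut. A tert-alkyl ether is the one ether in the molecule that falls to dilute acid, so it is orthogonal to the benzyl and methyl ethers. The demand is that this acid step comes before the sulfate exists.

**19 to 8 and 14 (key disconnection).** Ring A is taken apart at C4a–C5, C5–C6 and C7–C8. C5 and C8 go back to the two carbons of the diazoacetyl group of 8 (C8 shifting back from C8a to the acyl carbon), and C6 and C7 go back to the two carbons of 14. O5 and O7 then come from two different molecules: O5 from the acyl oxygen of 8, and O7, already carrying its own protecting group, from 14. Their differentiation is therefore a matter of construction, not of selective protection. The gain is large: a bicyclic chromone with four differentiated oxygens becomes a monocyclic pyranone and a two-carbon alkyne. In one sentence, ring A is annulated last onto a finished ring C/ring B unit by a Wolff rearrangement, ketene–alkyne cycloaddition, 4π opening and 6π electrocyclisation cascade of 8 with 14. The demand is that the forward cascade forms the ketene cleanly, adds 14 in the right orientation and closes at the one free ring carbon next to the side chain.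

**8 to 6.** The C–C bond between the acyl carbon and the diazo carbon is cut. The gain is a stable carboxylic acid. The demand is acylation of a one-carbon diazoalkane without attack on the pyranone double bond.

**6 to 5.** Only the oxidation level of the exocyclic carbon changes. The demand is an oxidant that spares the benzyl ethers and the electron-rich ring B.

**5 to 3 and 4.** The C2–C1' bond between ring C and ring B is cut. It is made early, on a small robust pyranone, from a commercial boronic acid. The demand is a cross-coupling under base mild enough for the pyranone.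

**3 to 2 to 1.** The O–benzyl bond and then the C–Br bond are cut. The free enolic hydroxyl of 1 directs the halogen to the neighbouring ring carbon and is then capped. 1 is a cheap fermentation product that already holds O1, C2, C3–O and C4=O of the target.

**14 to 9 and 10.** The O–C(sp) bond is cut. Both partners are bulk chemicals. The demand is only careful handling of a volatile, heat-sensitive ynol ether.

## Other disconnections considered

**Alternative 1:** The first route that comes to mind cuts O1–C2 and the C3–O bond of ring C. Forward, a Claisen–Schmidt condensation of an O4',O6'-protected phloroacetophenone with the benzyl-protected ring B aldehyde would give chalcone A1, and an Algar–Flynn–Oyamada oxidative cyclisation would give flavonol A2. The chosen plan is preferred on three grounds. O5 and O7 of A1 come from the equivalent oxygens of a phloroglucinol and can only be told apart by selective protection, which is the very problem of the target. A 6'-alkoxy group on a 2'-hydroxychalcone twists the enone and is known as a class effect to divert this cyclisation towards the five-membered aurone. A2 is also formed with O3–H free, so a further blocking step is needed before O7 can be unmasked and sulfated.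

**Alternative 2:** The C2–C1' bond is cut at the end. Forward, a Suzuki–Miyaura coupling would join 2-iodochromone A3 to 4. This moves only the easiest bond of the molecule. A3 still needs rings A and C built from a phloroglucinol with the O5/O7 problem unsolved, and its iodine has to be introduced by metalation at C2 of a 3-alkoxychromone, a step that competes with ring opening. The step count would be higher and the key step would carry none of the real difficulty.

**Alternative 3:** Ring A is cut at C4a–C5 and C8–C8a. Forward, a [4+2] cycloaddition of bromopyranone A4 with a 1-alkoxy-1,3-bis(silyloxy)butadiene, followed by loss of hydrogen bromide and an alcohol, would lead towards 20. The regiochemistry is right on paper, since the nucleophilic diene terminus meets the oxygen-bearing carbon. However, the C5=C6 bond of a 4-pyranone is part of a vinylogous ester with some aromatic character and is a poor dienophile, so conjugate addition and ring opening by the nucleophilic diene are the expected competitors. Both new oxygens would also arrive as equally labile silyl ethers. The chosen cascade asks the pyranone double bond only to act as the end of a triene, and its other elementary steps (ketene plus ynol ether, electrocyclic opening and closure) are intrinsically fast.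

Key step: step 7

Assumption: the target is taken as the neutral hydrogen sulfate drawn in the SMILES. It would be released from its triethylammonium salt by cation exchange in the last step and kept cold, because aryl hydrogen sulfates hydrolyse on standing in the acid form.

## Route

Step 1
Reactants: 1 kojic acid (5-hydroxy-2-(hydroxymethyl)-4H-pyran-4-one)
Product: 2 2-bromo-3-hydroxy-6-(hydroxymethyl)-4H-pyran-4-one
Conditions: NBS (1.05 equiv), MeCN/H2O, 0 to 20 °C
Reagents that add atoms: N-bromosuccinimide, O=C1CCC(=O)N1Br
Why: Electrophilic bromination; the free enolic hydroxyl activates the neighbouring ring carbon (the CH next to O1), the usual site at which 1 takes electrophiles, as in an ortho-substitution of a phenol.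

Step 2
Reactants: 2 2-bromo-3-hydroxy-6-(hydroxymethyl)-4H-pyran-4-one
Product: 3 3-(benzyloxy)-2-bromo-6-(hydroxymethyl)-4H-pyran-4-one
Conditions: BnBr, K2CO3, DMF, 20 °C
Reagents that add atoms: benzyl bromide, BrCc1ccccc1
Why: Williamson ether synthesis; carbonate deprotonates only the acidic enolic hydroxyl, so the primary alcohol is not alkylated.

Step 3
Reactants: 3 3-(benzyloxy)-2-bromo-6-(hydroxymethyl)-4H-pyran-4-one; 4 [4-(benzyloxy)-3-methoxyphenyl]boronic acid
Product: 5 3-(benzyloxy)-2-[4-(benzyloxy)-3-methoxyphenyl]-6-(hydroxymethyl)-4H-pyran-4-one
Conditions: Pd(PPh3)4 (5 mol %), K2CO3, 1,4-dioxane/H2O, 85 °C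
Reagents that add atoms: none
Why: Suzuki–Miyaura coupling; the C–Br bond is that of a beta-bromo enone and should add readily to zerovalent palladium, and aqueous carbonate is mild enough for the pyranone ring and the free alcohol.

Step 4
Reactants: 5 3-(benzyloxy)-2-[4-(benzyloxy)-3-methoxyphenyl]-6-(hydroxymethyl)-4H-pyran-4-one
Product: 6 5-(benzyloxy)-6-[4-(benzyloxy)-3-methoxyphenyl]-4-oxo-4H-pyran-2-carboxylic acid
Conditions: TEMPO (20 mol %), PhI(OAc)2 (2.2 equiv), MeCN/H2O, 20 °C
Reagents that add atoms: water, O
Why: Oxoammonium-mediated oxidation of the primary alcohol through the aldehyde hydrate to the acid; the metal-free oxidant should leave the benzyl ethers and the electron-rich ring B untouched.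

Step 5
Reactants: 6 5-(benzyloxy)-6-[4-(benzyloxy)-3-methoxyphenyl]-4-oxo-4H-pyran-2-carboxylic acid
Product: 8 3-(benzyloxy)-2-[4-(benzyloxy)-3-methoxyphenyl]-6-(2-diazoacetyl)-4H-pyran-4-one, via acid chloride 7 (not isolated)
Conditions: (COCl)2, DMF (cat.), CH2Cl2, 0 to 20 °C; evaporate; CH2N2 (3 equiv), Et2O/THF, 0 °C
Reagents that add atoms: diazomethane, C=[N+]=[N-]; oxalyl chloride, O=C(Cl)C(Cl)=O (its chlorine stays in 7 only)
Why: Acid chloride formation followed by C-acylation of diazomethane, the first stage of an Arndt–Eistert sequence; a second equivalent of diazomethane takes up the hydrogen chloride so that the diazoketone is not converted into the chloromethyl ketone.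

Step 6
Reactants: 9 potassium tert-butoxide; 10 trichloroethylene
Product: 14 tert-butoxyethyne, via dichlorovinyl ether 11 (not isolated), via chloroethynyl ether 12 (not isolated), via lithium acetylide 13 (not isolated)
Conditions: THF, -50 to 20 °C; n-BuLi (2.2 equiv), -78 to -40 °C; H2O, -78 °C; distil cold
Reagents that add atoms: n-butyllithium, [Li]CCCC (its lithium stays in 13 only; no atom of it remains in 14)
Why: Established alkoxyacetylene synthesis: addition–elimination of the alkoxide on trichloroethylene gives the (E)-dichlorovinyl ether 11; n-butyllithium dehydrochlorinates it to 12 and exchanges the remaining chlorine for lithium to give 13, which is protonated.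

Step 7
Reactants: 8 3-(benzyloxy)-2-[4-(benzyloxy)-3-methoxyphenyl]-6-(2-diazoacetyl)-4H-pyran-4-one; 14 tert-butoxyethyne
Product: 19 3-(benzyloxy)-2-[4-(benzyloxy)-3-methoxyphenyl]-7-(tert-butoxy)-5-hydroxy-4H-chromen-4-one, via pyranonylketene 15 (not isolated), via cyclobutenone 16 (not isolated), via dienylketene 17 (not isolated), via dienone tautomer 18 (not isolated)
Conditions: 14 (4 equiv), hν (450 nm LEDs), CH2Cl2, 20 °C; evaporate; toluene, 90 °C
Reagents that add atoms: none
Why: This is a benzannulation of the Danheiser type in its diazoketone version; the closest known reactions are the annulations of vinyl and heteroaryl diazomethyl ketones with alkoxy- or siloxyacetylenes to resorcinol monoethers. Light of 450 nm excites only the diazoketone band of 8, nitrogen leaves and the pyranonyl group shifts to the former diazo carbon (Wolff rearrangement) to give ketene 15, whose vinyl unit is the C5=C6 bond of the pyranone. The polarised triple bond of 14 adds to the ketene C=C in a [2+2] cycloaddition, its nucleophilic CH terminus bonding to the ketene carbonyl carbon, so that 16 carries the tert-butoxy group on C3 and the pyranone on C4, which fixes the ether oxygen meta to the ketene oxygen (O7 against O5). On heating, 16 opens by a reversible conrotatory 4π electrocyclisation to 17; only the rotamer with the pyranone turned towards the ketene can go on, and the other one re-closes. Ring A is then closed by a thermally allowed disrotatory 6π electrocyclisation that joins the ketene carbon (future C5) to pyranone C5 (future C4a), the only possible terminus because the other neighbour of pyranone C6 is O1. The resulting dienone 18 tautomerises irreversibly to 19, since its C4a–H lies between two carbonyl groups and the shift gains the aromaticity of ring A and the hydrogen bond from O5–H to the C4 carbonyl. No lasting stereocentre is formed (the sp3 carbons of 16 and 18 are erased), so the selectivities needed are the orientation of the [2+2] step, the site of closure and the chemoselective excitation, secured by the ynol ether polarisation, by O1 and by the wavelength. Excess 14 is evaporated before heating because it fragments to ketene and isobutene on warming.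

Step 8
Reactants: 19 3-(benzyloxy)-2-[4-(benzyloxy)-3-methoxyphenyl]-7-(tert-butoxy)-5-hydroxy-4H-chromen-4-one
Product: 20 3-(benzyloxy)-2-[4-(benzyloxy)-3-methoxyphenyl]-5,7-dihydroxy-4H-chromen-4-one
Conditions: TFA/CH2Cl2 (1:4), 0 °C
Reagents that add atoms: none
Why: Acidolysis of an aryl tert-butyl ether through the tert-butyl cation, which leaves as isobutene; benzyl and methyl ethers should survive cold dilute acid, and ring A is deactivated towards re-alkylation by the C4 carbonyl.

Step 9
Reactants: 20 3-(benzyloxy)-2-[4-(benzyloxy)-3-methoxyphenyl]-5,7-dihydroxy-4H-chromen-4-one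
Product: 21 triethylammonium 3-(benzyloxy)-2-[4-(benzyloxy)-3-methoxyphenyl]-5-hydroxy-4-oxo-4H-chromen-7-yl sulfate
Conditions: SO3·NEt3 (3 equiv), DMF, 40 °C
Reagents that add atoms: sulfur trioxide–triethylamine complex, CC[N+](CC)(CC)S(=O)(=O)[O-]
Why: O-Sulfation with a sulfur trioxide–amine complex; O7–H is the only unhindered, non-chelated hydroxyl, while O5–H is held in a hydrogen bond to the C4 carbonyl and is hardly nucleophilic.

Step 10
Reactants: 21 triethylammonium 3-(benzyloxy)-2-[4-(benzyloxy)-3-methoxyphenyl]-5-hydroxy-4-oxo-4H-chromen-7-yl sulfate
Product: 22 3,5-dihydroxy-2-(4-hydroxy-3-methoxyphenyl)-4-oxo-4H-chromen-7-yl hydrogen sulfate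
Conditions: H2 (1 atm), Pd/C (10 %), MeOH/THF, 20 °C; Dowex 50W (H+ form), MeOH/H2O, 0 °C; lyophilise
Reagents that add atoms: none
Why: Hydrogenolysis of the two benzyl ethers under neutral conditions, which should leave the aryl sulfate and the C2=C3 bond of the flavonol intact; brief cold cation exchange then gives the acid form.

## Compound list

1 | kojic acid (5-hydroxy-2-(hydroxymethyl)-4H-pyran-4-one) | O=c1cc(CO)occ1O | starting material
2 | 2-bromo-3-hydroxy-6-(hydroxymethyl)-4H-pyran-4-one | O=c1cc(CO)oc(Br)c1O | intermediate
3 | 3-(benzyloxy)-2-bromo-6-(hydroxymethyl)-4H-pyran-4-one | O=c1cc(CO)oc(Br)c1OCc1ccccc1 | intermediate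
4 | [4-(benzyloxy)-3-methoxyphenyl]boronic acid | COc1cc(B(O)O)ccc1OCc1ccccc1 | starting material
5 | 3-(benzyloxy)-2-[4-(benzyloxy)-3-methoxyphenyl]-6-(hydroxymethyl)-4H-pyran-4-one | COc1cc(-c2oc(CO)cc(=O)c2OCc2ccccc2)ccc1OCc1ccccc1 | intermediate
6 | 5-(benzyloxy)-6-[4-(benzyloxy)-3-methoxyphenyl]-4-oxo-4H-pyran-2-carboxylic acid | COc1cc(-c2oc(C(=O)O)cc(=O)c2OCc2ccccc2)ccc1OCc1ccccc1 | intermediate
7 | 5-(benzyloxy)-6-[4-(benzyloxy)-3-methoxyphenyl]-4-oxo-4H-pyran-2-carbonyl chloride | COc1cc(-c2oc(C(=O)Cl)cc(=O)c2OCc2ccccc2)ccc1OCc1ccccc1 | intermediate
8 | 3-(benzyloxy)-2-[4-(benzyloxy)-3-methoxyphenyl]-6-(2-diazoacetyl)-4H-pyran-4-one | COc1cc(-c2oc(C(=O)C=[N+]=[N-])cc(=O)c2OCc2ccccc2)ccc1OCc1ccccc1 | intermediate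
9 | potassium tert-butoxide | CC(C)(C)[O-].[K+] | starting material
10 | trichloroethylene | ClC=C(Cl)Cl | starting material
11 | tert-butyl (E)-1,2-dichlorovinyl ether | CC(C)(C)O/C(Cl)=C\Cl | intermediate
12 | tert-butyl chloroethynyl ether | CC(C)(C)OC#CCl | intermediate
13 | lithium tert-butoxyacetylide | CC(C)(C)OC#C[Li] | intermediate
14 | tert-butoxyethyne | CC(C)(C)OC#C | intermediate
15 | 2-{5-(benzyloxy)-6-[4-(benzyloxy)-3-methoxyphenyl]-4-oxo-4H-pyran-2-yl}ethenone (pyranonylketene) | COc1cc(-c2oc(C=C=O)cc(=O)c2OCc2ccccc2)ccc1OCc1ccccc1 | intermediate
16 | 4-{5-(benzyloxy)-6-[4-(benzyloxy)-3-methoxyphenyl]-4-oxo-4H-pyran-2-yl}-3-(tert-butoxy)cyclobut-2-en-1-one (racemic, transient stereocentre) | O=C1C=C(OC(C)(C)C)C1c1cc(=O)c(OCc2ccccc2)c(-c2ccc(OCc3ccccc3)c(OC)c2)o1 | intermediate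
17 | 4-{5-(benzyloxy)-6-[4-(benzyloxy)-3-methoxyphenyl]-4-oxo-4H-pyran-2-yl}-3-(tert-butoxy)buta-1,3-dien-1-one, ketene arm and pyranone cis across the C3=C4 bond | O=C=C/C(OC(C)(C)C)=C\c1cc(=O)c(OCc2ccccc2)c(-c2ccc(OCc3ccccc3)c(OC)c2)o1 | intermediate
18 | 3-(benzyloxy)-2-[4-(benzyloxy)-3-methoxyphenyl]-7-(tert-butoxy)-4aH-chromene-4,5-dione (racemic, transient stereocentre) | O=C1C=C(OC(C)(C)C)C=C2OC(c3ccc(OCc4ccccc4)c(OC)c3)=C(OCc3ccccc3)C(=O)C12 | intermediate
19 | 3-(benzyloxy)-2-[4-(benzyloxy)-3-methoxyphenyl]-7-(tert-butoxy)-5-hydroxy-4H-chromen-4-one | COc1cc(-c2oc3cc(OC(C)(C)C)cc(O)c3c(=O)c2OCc2ccccc2)ccc1OCc1ccccc1 | intermediate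
20 | 3-(benzyloxy)-2-[4-(benzyloxy)-3-methoxyphenyl]-5,7-dihydroxy-4H-chromen-4-one | COc1cc(-c2oc3cc(O)cc(O)c3c(=O)c2OCc2ccccc2)ccc1OCc1ccccc1 | intermediate
21 | triethylammonium 3-(benzyloxy)-2-[4-(benzyloxy)-3-methoxyphenyl]-5-hydroxy-4-oxo-4H-chromen-7-yl sulfate | COc1cc(-c2oc3cc(OS(=O)(=O)[O-])cc(O)c3c(=O)c2OCc2ccccc2)ccc1OCc1ccccc1.CC[NH+](CC)CC | intermediate
22 | 3,5-dihydroxy-2-(4-hydroxy-3-methoxyphenyl)-4-oxo-4H-chromen-7-yl hydrogen sulfate | COc1cc(-c2oc3cc(OS(=O)(=O)O)cc(O)c3c(=O)c2O)ccc1O | target

## Step count and least certain steps

Total step count: 10 (nine on the main line and one for 14). Longest linear sequence: 9 steps, from 1 to 22 through steps 1 to 5 and 7 to 10.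

**Step 7 (key step).** The ketene 15 may be lost to dimerisation or to traces of water before 14 intercepts it. The diazo group of 8 may add to the electron-rich triple bond as a 1,3-dipole in the dark. The thermal stage may stall at the cyclobutenone, or the tert-butyl enol ether may lose isobutene before ring closure.
Fallback (sets out from 8, returns at 19): the same ketene would be made in the dark by a classical dehydrochlorination. An Arndt–Eistert homologation of 8 (PhCO2Ag, Et3N, THF/H2O) would give 2-{5-(benzyloxy)-6-[4-(benzyloxy)-3-methoxyphenyl]-4-oxo-4H-pyran-2-yl}acetic acid F1. Oxalyl chloride would convert it into the corresponding acetyl chloride F2. Slow addition of F2 to Et3N and 14 in CH2Cl2 would generate 15 by elimination of hydrogen chloride and trap it as 16, and heating in toluene would complete the sequence to 19.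

**Step 5.** Diazomethane may undergo 1,3-dipolar cycloaddition to the pyranone C=C bond, which in 7 is flanked by the ring carbonyl and the acid chloride. Hydrogen chloride may also convert the diazoketone into the chloromethyl ketone.
Fallback (sets out from 6, returns at 8): the diazo group would be installed by diazo transfer, with no diazoalkane. Acid chloride 7, made as before, would be coupled with Me4Sn under PdCl2(PPh3)2 catalysis (Stille ketone synthesis) to give 6-acetyl-3-(benzyloxy)-2-[4-(benzyloxy)-3-methoxyphenyl]-4H-pyran-4-one F3. Its lithium enolate (LiN(SiMe3)2, THF, -78 °C) would be trifluoroacetylated with 2,2,2-trifluoroethyl trifluoroacetate to the 1,3-diketone F4, which is not isolated. Deacylative diazo transfer with methanesulfonyl azide, Et3N and water in MeCN would then give 8.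

**Step 9.** Sulfation may be sluggish because the O7 phenol is a vinylogous acid and a weak nucleophile. Forcing it may bring some reaction at O5, and the amphiphilic salt may be lost on purification.
Fallback (sets out from 20, returns at 21): the sulfate would be introduced as a neutral, chromatographable diester. 2,2,2-Trichloroethyl chlorosulfate with Et3N and DMAP in THF would give 3-(benzyloxy)-2-[4-(benzyloxy)-3-methoxyphenyl]-5-hydroxy-4-oxo-4H-chromen-7-yl 2,2,2-trichloroethyl sulfate F5. Reductive fragmentation of F5 with zinc and triethylammonium formate in MeOH would then give 21.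

**Step 10.** Hydrogenolysis may be slow or incomplete on the ionic substrate, the C2=C3 bond may be over-reduced on long exposure, and the sulfate may be hydrolysed while the salt is exchanged to the acid form.
Fallback (sets out from 20, returns at 22): the order of the last two operations would be inverted. Hydrogenolysis of 20 (H2, Pd/C) would give isorhamnetin F6. One equivalent of SO3·NEt3 at low temperature should then attack the most acidic, unhindered O7–H in preference to O4'–H and O3–H (O5–H is chelated) to give the triethylammonium salt of the target, F7. F7 would be freed from regioisomers by reversed-phase chromatography and converted into 22 by cold cation exchange. This fallback gives up the guaranteed regiochemistry and is a last resort.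

## Further compounds

F1 | step 7 | 2-{5-(benzyloxy)-6-[4-(benzyloxy)-3-methoxyphenyl]-4-oxo-4H-pyran-2-yl}acetic acid | COc1cc(-c2oc(CC(=O)O)cc(=O)c2OCc2ccccc2)ccc1OCc1ccccc1
F2 | step 7 | 2-{5-(benzyloxy)-6-[4-(benzyloxy)-3-methoxyphenyl]-4-oxo-4H-pyran-2-yl}acetyl chloride | COc1cc(-c2oc(CC(=O)Cl)cc(=O)c2OCc2ccccc2)ccc1OCc1ccccc1
F3 | step 5 | 6-acetyl-3-(benzyloxy)-2-[4-(benzyloxy)-3-methoxyphenyl]-4H-pyran-4-one | COc1cc(-c2oc(C(C)=O)cc(=O)c2OCc2ccccc2)ccc1OCc1ccccc1
F4 | step 5 | 1-{5-(benzyloxy)-6-[4-(benzyloxy)-3-methoxyphenyl]-4-oxo-4H-pyran-2-yl}-4,4,4-trifluorobutane-1,3-dione | COc1cc(-c2oc(C(=O)CC(=O)C(F)(F)F)cc(=O)c2OCc2ccccc2)ccc1OCc1ccccc1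
F5 | step 9 | 3-(benzyloxy)-2-[4-(benzyloxy)-3-methoxyphenyl]-5-hydroxy-4-oxo-4H-chromen-7-yl 2,2,2-trichloroethyl sulfate | COc1cc(-c2oc3cc(OS(=O)(=O)OCC(Cl)(Cl)Cl)cc(O)c3c(=O)c2OCc2ccccc2)ccc1OCc1ccccc1
F6 | step 10 | isorhamnetin (3,5,7-trihydroxy-2-(4-hydroxy-3-methoxyphenyl)-4H-chromen-4-one) | COc1cc(-c2oc3cc(O)cc(O)c3c(=O)c2O)ccc1O
F7 | step 10 | triethylammonium salt of the target | COc1cc(-c2oc3cc(OS(=O)(=O)[O-])cc(O)c3c(=O)c2O)ccc1O.CC[NH+](CC)CC
A1 | alternative 1 | (E)-3-[4-(benzyloxy)-3-methoxyphenyl]-1-[2-hydroxy-4,6-bis(methoxymethoxy)phenyl]prop-2-en-1-one | COCOc1cc(O)c(C(=O)/C=C/c2ccc(OCc3ccccc3)c(OC)c2)c(OCOC)c1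
A2 | alternative 1 | 2-[4-(benzyloxy)-3-methoxyphenyl]-3-hydroxy-5,7-bis(methoxymethoxy)-4H-chromen-4-one | COCOc1cc(OCOC)c2c(c1)oc(-c1ccc(OCc3ccccc3)c(OC)c1)c(O)c2=O
A3 | alternative 2 | 3-(benzyloxy)-2-iodo-5,7-bis(methoxymethoxy)-4H-chromen-4-one | COCOc1cc(OCOC)c2c(c1)oc(I)c(OCc1ccccc1)c2=O
A4 | alternative 3 | 3-(benzyloxy)-2-[4-(benzyloxy)-3-methoxyphenyl]-5-bromo-4H-pyran-4-one | COc1cc(-c2occ(Br)c(=O)c2OCc2ccccc2)ccc1OCc1ccccc1
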